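7.10% is the excess of D over Q in the amber run at 2.50 h, with c_Z then at 11.6 mM.

| setting | amber | grey | teal | flask |
|---|---|---|---|---|
| Q | 0.050 M | 0.050 M | 0.050 M | 0.050 M |
| D | 0.050 M | 0.050 M | 0.050 M | 0.050 M |
| Z | 0.075 M | 0.30 M | 0.15 M | 0.150 M |
| G | 5.5 mM | 5.5 mM | 8.2 mM | 5.5 mM |
| remark | run made earlier | run made earlier | run made earlier |  |
| time |  |  |  | 3.0 h |

- amber (time / h: Q / %, D / %, X / %): 0.200: 38.2, 45.2, 12.1; 0.667: 26.4, 36.2, 24.2; 1.00: 23.4, 29.0, 31.0; 1.50: 19.1, 22.6, 33.8; 2.50: 17.0, 19.6, 42.6; 3.00: 16.1, 17.7, 43.5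
- grey (time / h: Q / %, D / %, X / %): 0.200: 15.6, 30.5, 32.9; 0.667: 4.3, 10.2, 48.9; 1.00: 2.5, 4.9, 51.9; 1.50: 0.6, 0.2, 52.1; 2.50: 0.4, 0.9, 55.6; 3.00: 0, 0, 54.4
- teal (time / h: Q / %, D / %, X / %): 0.667: 12.4, 21.3, 39.2; 1.33: 7.9, 12.6, 51.1; 2.00: 5.6, 6.5, 55.5; 2.50: 3.9, 2.9, 59.0; 3.00: 2.4, 1.6, 61.0

(readings scatter by 1 percentage point)

* part of the Q and D charged together that has reacted at 3.0 h
* excess of X over E in the product at 3.0 h
* excess of D over Q among what is left of the two at 3.0 h

- Z is single-handed; Q and D are mirror images of each other, charged as a racemate, each of them at the stated concentration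
- the numbers in the tables scatter by 1 percentage point (one standard deviation)
- reactions considered so far: Z + Q -> X; Z + D -> E; Q + L <-> D + L; L -> J; G -> L
- an excess is below zero if the other one leads
- the handed part of Z does not stay in what it makes, so the products of the two hands are mirror images too

1. Let e be the excess of D over Q among what is left, kQ and kD the rate constants of Q and D with Z, and kr the racemisation rate by L in each direction. You have two rates: Z widens e through (kQ − kD)·c_Z, and L closes it through 4·kr.

2. Balance them in a quasi-steady state and time drops out: e/(1 − e·e) = c_Z/C. Here C = 4·kr/(kQ − kD), the crossover concentration of Z. It belongs to a given c_L, as kr goes with c_L.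

3. Amber gives C = 0.162 M. That is a loose reading, since it rests on a gap of 2.6 percentage points and each reading scatters by 1 point.

4. The forecast says c 94%, eP 23%, eS 30%, its racemisation constant coming from the amber gap, “held in near balance while Z runs out”.

5. My own reckoning takes that c, which puts c_Z in the flask at 0.0560 M, and it takes C from amber, which was charged with the same 5.5 mM of G. Then c_Z/C is 0.345, and solving for e gives 31.1%. This is no check on the forecast, as both lean on amber.

The flask gives c 95.1%, eP 21.7% and eS 15.1%, with Z at 36.6% of its charge, or 0.0549 M.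

    Z + Q → X (k = 0.00550 M⁻¹ s⁻¹)
    Z + D → E (k = 0.00250 M⁻¹ s⁻¹)
    Q + L ⇌ D + L, rate k3*[L]*[Q] forward; the back reaction follows from the equilibrium constant (k = 0.170 M⁻¹ s⁻¹)
    L → J (k = 1.60 × 10⁻⁴ s⁻¹)
    G → L (k = 1.20 × 10⁻⁴ s⁻¹)

Put into the rule, that eS yields C = 0.357 M for this flask, against the amber reading of 0.162 M. Now take the neighbouring flask with 0.60 M of Z, where L stands at 28.8% as in the flask. Its c_Z ends at 0.500 M, so c_Z/C is 1.40, and the rule gives e = 70.5%. That neighbouring flask shows eS 69.7%.

(The readings are calculated with constants of no real substance, noise included.)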